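## Structural features

The target is a sesquiterpenoid ester built on a bicyclo[5.3.0]decane: a cyclopentane (C1–C2–C3–C4–C5) fused through the C1–C5 bond to a cycloheptanone (C5–C6–C7–C8–C9–C10–C1), with a 4-hydroxybenzoate on O6. It has six stereocentres, (1R,4R,5S,6R,8S,9S) in this numbering: the all-carbon quaternary C1 (methyl), the tertiary carbinol C4 (isopropyl), C5–H, the acyloxy carbon C6, the tertiary carbinol C8 (methyl) and the secondary carbinol C9. C4, C5 and C6 are contiguous, C8 and C9 are contiguous, and the two sets flank the C7 ketone; C1 touches C5 directly and C9 through C10. The ring fusion is trans. The C4 hydroxyl lies on the face of the C1 methyl (the lower face), while H5, O6, O8 and O9 lie on the other (upper) face. The fragile part is the α-acyloxy ketone with a tertiary α′-ketol next to a secondary alcohol, which is open to acyl migration, C6 epimerisation and ketol shifts in base; the tertiary C4 carbinol can dehydrate in strong acid. The real difficulties are the absolute configuration of the quaternary C1, a trans fusion next to it, and keeping the two carbonyl-level carbons C4 and C7 apart chemically. The feature used is that C1 carries a methyl, a three-carbon chain ending in carbonyl-level C4, and two ring arms, which is the prochiral carbon of a 4,4-disubstituted cyclohexadienone. C4 stands 1,4 to the C7 ketone across C5–C6 (an acyl-anion conjugate-addition retron), and the seven-membered ring is that six-membered ring plus C8.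

## Logic of the disconnections

23 ⇒ 22. The phenol O–CH2Ph bond is cut. The free phenol would compete in the acylation, so it is carried as a benzyl ether to the end. Nothing is gained in skeleton; the demand is a neutral deprotection that leaves the α-acyloxy ketol untouched, which requires that no alkene is left in 22.

22 ⇒ 21. The C8–O and C9–O bonds are cut together. A cis-diol on a ring is the retron of a syn-dihydroxylation of the C8=C9 alkene, and placing this last avoids any diol protection. Two stereocentres are removed. The forward step must deliver both oxygens to the upper face of an electron-poor trisubstituted alkene.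

21 ⇒ 19 + 20. The ester C–O bond is cut. This separates the aromatic fragment and leaves a secondary alcohol that is the only acylable hydroxyl in 19. The demand is selectivity over the tertiary C4 hydroxyl, which sterics provide.

19 ⇒ 18. The C6–O bond is cut. C6 is the only enolisable α′ position of the C7 enone, so oxygen can be put in by enolate oxidation. One stereocentre is removed. The forward step must bring oxygen to the upper face, which is the equatorial, thermodynamically preferred position.

18 ⇒ 17 ⇒ 15 + 16. The C4–isopropyl bond is cut after the C7 carbonyl is taken back to an allylic alcohol. Addition of 16 needs C4 to be the only ketone, hence the temporary reduction at C7. The C4 stereocentre and three carbons are removed. The forward addition must come from the upper face of a trans-fused cyclopentanone and must not enolise it.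

15 ⇒ 14 ⇒ 13 ⇒ 12. No skeletal bond is cut. C5 is inverted next to the C4 ketone (15 from 14), the C4 ketone is masked (14 from 13) and C7 is returned to the enone (13 from 12). The gain is that the trans fusion is traced back to the cis fusion that the ring-forming step gives. The demand is that the cis/trans equilibrium at C5 can be brought to the trans side.

12 ⇒ 10 ⇒ 8 + 9. The C7–C8 and C8–C9 bonds are cut. The C8(CH3) unit is taken out of the seven-membered ring, which leads back to a cyclohexanone enol ether and 9 as the one-carbon donor. The seven-membered ring and the C8 methyl are removed. The forward ring opening must break the internal C7–C9 bond of the cyclopropane, and the enol ether must lie specifically at C7=C9.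

8 ⇒ 7 ⇒ 6. Functional-group changes only: the C7=C9 enol ether comes from the C9=C10 enone by conjugate hydride addition with O-silylation, and the C4 ketal from the free ketone. The demand is chemoselective ketalisation of the saturated ketone next to the enone.

6 ⇒ 5. The C4–C5 bond is cut. C4 becomes an aldehyde and the second enone arm is restored, giving an achiral dienone. This removes the five-membered ring and both stereocentres (C1 and C5). The forward step must choose between two enantiotopic enone arms.

5 ⇒ 4 ⇒ 3. The aldehyde is traced to a terminal alkene (anti-Markovnikov oxidation) and the dienone to the enone (dehydrogenation). The demand is an alkene oxidation that tolerates the dienone.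

3 ⇒ 1 + 2. The C–C bonds made by annulation are cut (the bond from the α-carbon of 1 to the β-carbon of 2, and the ring C=C). This leads to two commercial compounds. 3 is formed racemic, which does not matter because its stereocentre becomes the prochiral carbon of 4.

## Other disconnections considered

Alternative 1: The cut takes out C1–C5 and C9–C10 and restores a C7–C9 bond. This gives the acyclic ene–vinylcyclopropane A1, in which a 1,1-disubstituted alkene (C10=C1) is tied through C2–C3–C4 (silyl ether on C4) to a 1-siloxy-1-vinylcyclopropane. Forward, [Rh(CO)2Cl]2 would promote the (5+2) cycloaddition to the cis-fused bicycle A2 with a C6=C7 silyl enol ether.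
- In favour: both rings form in one operation and the seven-membered ring arrives directly. On this point it is better than the chosen plan, which spends steps 5 to 8 on the ring expansion. The enol ether sits at C6=C7, where the target needs oxygen at C6 and the ketone at C7, which is also better.
- Against: the quaternary C1 must form by insertion of a 1,1-disubstituted alkene. Its absolute configuration is relayed from the C4 carbinol of A1, which must first be made enantiopure and is later oxidised, whereas 6 gets C1 from a catalyst. A2 lacks the C8 methyl and the C8=C9 unsaturation, which must be added on the side of the ketone away from the enol ether.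
- Equal: A2 is cis-fused, so the C5 inversion is needed there as well.
- Comparison: the mechanism is a metal-mediated cyclometalation with strain release rather than organocatalytic umpolung. Ring construction is shorter, but A1 takes more steps to assemble and more adjustments follow, so the overall length is comparable.

Alternative 2: The cut takes out C7–C8 and C1–C10 and leads to the vinylcyclopentene A3 and the vinyldiazo ester A4. Forward, a chiral dirhodium tetracarboxylate such as Rh2(S-DOSP)4 (dirhodium tetrakis[(S)-N-(dodecylbenzenesulfonyl)prolinate]) would cyclopropanate the terminal C6=C7 alkene of A3 with the vinylcarbene from A4. A Cope rearrangement in the same operation would then give the cycloheptadiene A5, a formal (4+3) annulation.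
- In favour: two fragments are joined convergently, and the seven-membered ring is formed directly with C8 already substituted and C8=C9 in place. That is better than the chosen plan on ring construction and on the regiochemistry of C8. The C5=C6 alkene leaves C5 and C6 open to a joint addition.
- Equal: C1 is set by a catalyst, as in 6.
- Against: the C8 substituent is an ester that must be reduced to a methyl, and C7 arrives as CH2 and must be oxidised. The sigmatropic step has to bond to the fully substituted C1. The trans C5–H and the C6 oxygen must still be created from a trisubstituted alkene next to the quaternary centre, with no better control than the chosen plan has.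
- Comparison: the step count should be similar, with more redox adjustment than in the chosen route.

Alternative 3: The cut takes out C1–CH3 and C5–C6 and gives the 3-substituted cyclopentenone A6, methylmagnesium bromide A7 and the dithiane aldehyde A8. Forward, Cu(OTf)2 with a chiral N-heterocyclic carbene ligand would catalyse conjugate addition of A7 to C1 of A6, with aldol capture at C5 by A8 in the same flask, to give A9.
- In favour: C1, C5 and C6 are formed in one step, and A9 as drawn carries all three in the configuration of the target. The C5–C6 bond is placed trans to the larger C1 substituent, so no later inversion at C5 is needed. That is better than the chosen plan, whose weakest point is that inversion. The C6 oxygen is installed at once, and the C4 ketone is free for the isopropyl addition.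
- Against: enantioselective methyl addition to a β-substituted cyclopentenone is one of the harder cases for this catalysis. The aldol capture uses a hindered α-quaternary aldehyde at a carbon next to the new quaternary centre. The seven-membered ring is still open and must be closed by a C8–C9 aldol after unmasking the acetal and the dithiane, on a crowded substrate.
- Comparison: on stereochemistry at C5 and C6 this alternative is the better one. On ring construction the chosen plan relies on more dependable closures (a 5-exo conjugate addition and a ring expansion). Step economy is probably equal or slightly in favour of the alternative.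

Key step: step 4

Remark on names: locants C1–C10 follow the numbering above (six-membered-ring compounds lack C8); "upper face" is the face of H5 in the target and "lower face" that of the C1 methyl.

Assumption: the sense of induction in step 4 is taken as catalyst-controlled; the precatalyst is written as the (5aS,10bR) antipode, and the (5aR,10bS) salt is used instead if that is the one that leads to (1R,5S)-6.

## Route

Step 1
Reactants: 1 2-methylpent-4-enal (racemic); 2 but-3-en-2-one
Product: 3 4-methyl-4-(prop-2-en-1-yl)cyclohex-2-en-1-one (racemic)
Conditions: H2SO4 (cat.), toluene, 50 °C, then reflux with water separator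
Reagents that add atoms: none
Why: Acid-catalysed Robinson annulation: the enol of the α-branched aldehyde adds to the protonated enone (Michael addition) and the keto aldehyde closes by aldol condensation; the quaternary carbon forms racemic, which is immaterial because it becomes a prochiral centre in step 2.

Step 2
Reactants: 3 4-methyl-4-(prop-2-en-1-yl)cyclohex-2-en-1-one
Product: 4 4-methyl-4-(prop-2-en-1-yl)cyclohexa-2,5-dien-1-one
Conditions: DDQ, 1,4-dioxane, reflux
Reagents that add atoms: none
Why: Quinone dehydrogenation of a 4,4-disubstituted cyclohexenone through its enol gives the cross-conjugated dienone, which cannot aromatise because C4 is quaternary; the isolated allyl group is not activated towards hydride abstraction.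

Step 3
Reactants: 4 4-methyl-4-(prop-2-en-1-yl)cyclohexa-2,5-dien-1-one
Product: 5 3-(1-methyl-4-oxocyclohexa-2,5-dien-1-yl)propanal
Conditions: PdCl2(PhCN)2 (cat.), CuCl2·2H2O (cat.), AgNO2 (cat.), O2 (1 atm), tBuOH/MeNO2, rt
Reagents that add atoms: dioxygen, O=O
Why: Nitrite-modified, aldehyde-selective Wacker oxidation of an unbiased terminal alkene places oxygen on the terminal carbon; the quaternary carbon next to the allylic CH2 further disfavours the Markovnikov mode, and the electron-poor dienone alkenes should not compete for the palladium.

Step 4
Reactants: 5 3-(1-methyl-4-oxocyclohexa-2,5-dien-1-yl)propanal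
Product: 6 (1R,5S)-cis-fused bicyclic enedione (hydrindene skeleton; ketones at C4 and C7; C9=C10; methyl on C1)
Conditions: (5aS,10bR)-2-(4-methoxyphenyl)-5a,10b-dihydro-4H,6H-indeno[2,1-b][1,2,4]triazolo[4,3-d][1,4]oxazin-2-ium tetrafluoroborate (10 mol%), KN(SiMe3)2 (10 mol%), toluene, 23 °C
Reagents that add atoms: none
Why: The triazolylidene freed by the base adds to the aldehyde carbon C4 and proton transfer gives the nucleophilic enaminol (Breslow intermediate), an acyl anion equivalent that adds to C5, the β-carbon of one enone arm; proton transfer and loss of the carbene then give the 1,4-diketone (intramolecular Stetter reaction). The closest known reaction type is the carbene-catalysed desymmetrising Stetter cyclisation of 4,4-disubstituted cyclohexadienones carrying a tethered aldehyde. The only ring closed is C1–C2–C3–C4–C5, in a 5-exo-trig conjugate addition. The three-atom tether can reach C5 only from the face of C1 on which it stands, so H5 ends cis to the C1 methyl; the relative configuration at C5 is fixed by substrate geometry. The absolute configuration at C1, and with it C5, is decided by which of the two enantiotopic arms is attacked, that is by the aminoindanol backbone of the catalyst, which shields one face of the enaminol. The step needs enantiotopic-group selection (catalyst), conjugate addition in preference to aldol or benzoin pathways (the cross-conjugated dienone is a good acceptor held three atoms from the acyl anion carbon, and only catalytic base is present), and survival of the second arm, which has no further aldehyde to react with and remains as the C7(=O)–C9=C10 enone.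

Step 5
Reactants: 6 (1R,5S)-cis-fused bicyclic enedione
Product: 7 (1R,5S)-C4 ethylene ketal of 6 (spiro-1,3-dioxolane at C4; C7 enone unchanged)
Conditions: (Me3SiOCH2)2, Me3SiOTf (cat.), CH2Cl2, −78 to −20 °C; pyridine
Reagents that add atoms: 1,2-bis(trimethylsilyloxy)ethane, C[Si](C)(C)OCCO[Si](C)(C)C
Why: Silyl-transfer ketalisation under aprotic low-temperature conditions converts the saturated cyclopentanone much faster than the less electrophilic conjugated carbonyl; C5 is not at risk because the cis-fused six–five ketone is the stable epimer.

Step 6
Reactants: 7 (1R,5S)-C4 ethylene ketal enone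
Product: 8 (1R,5S)-C7 triethylsilyl enol ether (C7=C9; C10 now CH2; C4 dioxolane)
Conditions: Et3SiH, RhCl(PPh3)3 (cat.), THF, 50 °C
Reagents that add atoms: triethylsilane, CC[SiH](CC)CC
Why: Rhodium-catalysed 1,4-hydrosilylation of an enone with a monohydrosilane puts hydride on C10 and silicon on oxygen, so the enol ether is fixed regiospecifically at C7=C9 and not towards C6; no stereocentre is formed.

Step 7
Reactants: 8 (1R,5S)-C7 triethylsilyl enol ether; 9 1,1-diiodoethane
Product: 10 (1R,5S)-siloxycyclopropane (C8 carrying H and CH3 bridges C7 and C9; OSiEt3 on C7; C4 dioxolane; mixture at C7, C8, C9)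
Conditions: Et2Zn, CH2Cl2, 0 °C to rt
Reagents that add atoms: none
Why: Furukawa-type Simmons–Smith cyclopropanation with the ethylidene zinc carbenoid on the electron-rich silyl enol ether inserts C8 with its methyl between C7 and C9; the new stereocentres form as a mixture that does not matter because all three are destroyed in step 8.

Step 8
Reactants: 10 (1R,5S)-siloxycyclopropane
Product: 12 (1R,5S)-cis-fused C4-ketal cycloheptenone (bicyclo[5.3.0]dec-8-en-7-one; methyls on C1 and C8), via β-chloro ketone 11 (not isolated)
Conditions: FeCl3, DMF, 0 °C to rt; then NaOAc, MeOH, 65 °C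
Reagents that add atoms: none
Why: Ito–Saegusa ring expansion: one-electron oxidation of the siloxycyclopropane by trivalent iron opens the internal C7–C9 bond to the ring-enlarged β-keto radical, which takes chlorine from a second FeCl3 to give 11; acetate then eliminates HCl across C8–C9 to the conjugated 2-methylcycloheptenone.

Step 9
Reactants: 12 (1R,5S)-cis-fused C4-ketal cycloheptenone
Product: 13 (1R,5S)-cis-fused C4-ketal allylic alcohol (bicyclo[5.3.0]dec-8-en-7-ol; C7 configuration not defined)
Conditions: NaBH4, CeCl3·7H2O, MeOH, −20 °C
Reagents that add atoms: none
Why: Luche 1,2-reduction masks the C7 carbonyl as an allylic alcohol so that C4 can later be the only ketone; the C7 configuration is immaterial because the centre is re-oxidised in step 12.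

Step 10
Reactants: 13 (1R,5S)-cis-fused C4-ketal allylic alcohol
Product: 15 (1R,5R)-trans-fused 7-hydroxy-1,8-dimethylbicyclo[5.3.0]dec-8-en-4-one, via cis-fused hydroxy ketone 14 (not isolated)
Conditions: pyridinium p-toluenesulfonate, acetone/H2O, 55 °C; then K2CO3, MeOH, rt; chromatography, recovered 14 re-equilibrated
Reagents that add atoms: water, O
Why: Mild acid-catalysed ketal hydrolysis frees the C4 ketone without ionising the allylic alcohol, and base then equilibrates C5 through the C4 enolate. In the five–seven system the seven-membered ring can supply the wide torsion angle a trans-fused cyclopentanone needs, so the trans isomer (H5 anti to the C1 methyl) should be reachable under thermodynamic control, unlike the six–five stage where cis is strongly preferred.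

Step 11
Reactants: 15 (1R,5R)-trans-fused hydroxy ketone; 16 isopropylmagnesium chloride
Product: 17 (1R,4R,5R)-4-isopropyl-1,8-dimethyl-trans-bicyclo[5.3.0]dec-8-ene-4,7-diol (C7 configuration not defined)
Conditions: CeCl3 (anhydrous), THF, −78 to 0 °C; NH4Cl (aq)
Reagents that add atoms: none
Why: Organocerium addition, whose low basicity suppresses enolisation and β-hydride reduction of the cyclopentanone; the reagent approaches C4 from the upper face next to H5, away from the pseudo-axial C1 methyl, so the new hydroxyl ends cis to that methyl (4R). One further equivalent is consumed by the C7 hydroxyl.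

Step 12
Reactants: 17 (1R,4R,5R)-diol
Product: 18 (1R,4R,5R)-4-hydroxy-4-isopropyl-1,8-dimethyl-trans-bicyclo[5.3.0]dec-8-en-7-one
Conditions: Dess–Martin periodinane, NaHCO3, CH2Cl2, 0 °C to rt
Reagents that add atoms: none
Why: Oxidation of the only secondary alcohol restores the C7 enone from either C7 epimer; the tertiary C4 alcohol cannot be oxidised.

Step 13
Reactants: 18 (1R,4R,5R)-hydroxy enone
Product: 19 (1R,4R,5S,6R)-4,6-dihydroxy-4-isopropyl-1,8-dimethyl-trans-bicyclo[5.3.0]dec-8-en-7-one
Conditions: KN(SiMe3)2 (2.2 equiv), THF, −78 °C; then 3-phenyl-2-(phenylsulfonyl)oxaziridine, −78 °C; NH4Cl (aq)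
Reagents that add atoms: 3-phenyl-2-(phenylsulfonyl)oxaziridine (Davis oxaziridine), O=S(=O)(c1ccccc1)N1OC1c1ccccc1
Why: After the C4 alkoxide forms, kinetic deprotonation of the enone at its α′ carbon C6 gives the cross-conjugated enolate, which is hydroxylated by the oxaziridine. Oxygen should enter from the upper face, because the lower face of C6 is 1,3-syn to the axial C1 methyl; this gives the equatorial 6R alcohol, which is also the epimer favoured if C6 equilibrates.

Step 14
Reactants: 19 (1R,4R,5S,6R)-dihydroxy enone; 20 4-(benzyloxy)benzoyl chloride
Product: 21 (1R,4R,5S,6R)-4-hydroxy-4-isopropyl-1,8-dimethyl-7-oxo-trans-bicyclo[5.3.0]dec-8-en-6-yl 4-(benzyloxy)benzoate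
Conditions: Et3N, 4-(dimethylamino)pyridine (cat.), CH2Cl2, 0 °C to rt
Reagents that add atoms: none
Why: Nucleophile-catalysed acylation of the only secondary hydroxyl; the hindered tertiary C4 hydroxyl does not react under these conditions, and the benzyl ether keeps the phenol out of the acylation.

Step 15
Reactants: 21 enone ester
Product: 22 (1R,4R,5S,6R,8S,9S)-4,8,9-trihydroxy-4-isopropyl-1,8-dimethyl-7-oxo-trans-bicyclo[5.3.0]decan-6-yl 4-(benzyloxy)benzoate
Conditions: OsO4 (cat.), N-methylmorpholine N-oxide, citric acid, tBuOH/H2O, rt
Reagents that add atoms: N-methylmorpholine N-oxide, C[N+]1([O-])CCOCC1; water, O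
Why: Catalytic syn-dihydroxylation of the trisubstituted enone alkene, run slightly acidic to speed osmate ester hydrolysis and spare the α-acyloxy ketone. Osmium should approach from the upper face, opposite the axial C1 methyl that is 1,3 to C9, so both hydroxyls end on the face of H5 (8S,9S).

Step 16
Reactants: 22 benzyl-protected triol ester
Product: 23 (1R,4R,5S,6R,8S,9S)-4,8,9-trihydroxy-4-isopropyl-1,8-dimethyl-7-oxo-trans-bicyclo[5.3.0]decan-6-yl 4-hydroxybenzoate (CNP0241001.1)
Conditions: H2 (1 atm), Pd/C, EtOAc, rt
Reagents that add atoms: none
Why: Hydrogenolysis of the benzyl aryl ether under neutral conditions; no alkene is left, and the ketone, the ester and the alcohols are inert.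

## Compound list

1 | 2-methylpent-4-enal (racemic) | C=CCC(C)C=O | starting material
2 | but-3-en-2-one | CC(=O)C=C | starting material
3 | 4-methyl-4-(prop-2-en-1-yl)cyclohex-2-en-1-one (racemic) | C=CCC1(C)CCC(=O)C=C1 | intermediate
4 | 4-methyl-4-(prop-2-en-1-yl)cyclohexa-2,5-dien-1-one | C=CCC1(C)C=CC(=O)C=C1 | intermediate
5 | 3-(1-methyl-4-oxocyclohexa-2,5-dien-1-yl)propanal | O=CCCC1(C)C=CC(=O)C=C1 | intermediate
6 | (1R,5S)-cis-fused bicyclic enedione (C4 and C7 ketones, C9=C10, C1 methyl) | O=C1CC[C@]2(C)C=CC(=O)C[C@H]12 | intermediate
7 | (1R,5S)-C4 ethylene ketal of 6 | O1CCOC13CC[C@]2(C)C=CC(=O)C[C@@H]23 | intermediate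
8 | (1R,5S)-C7 triethylsilyl enol ether (C7=C9), C4 ketal | O1CCOC13CC[C@]2(C)CC=C(O[Si](CC)(CC)CC)C[C@@H]23 | intermediate
9 | 1,1-diiodoethane | CC(I)I | starting material
10 | (1R,5S)-siloxycyclopropane, C8(H)(CH3) bridging C7 and C9 (mixture at C7, C8, C9) | O1CCOC13CC[C@]2(C)CC4C(C)C4(O[Si](CC)(CC)CC)C[C@@H]23 | intermediate
11 | (1R,5S)-9-chloro-1,8-dimethyl-cis-bicyclo[5.3.0]decan-7-one, C4 ketal (mixture at C8, C9) | O1CCOC13CC[C@]2(C)CC(Cl)C(C)C(=O)C[C@@H]23 | intermediate (not isolated)
12 | (1R,5S)-1,8-dimethyl-cis-bicyclo[5.3.0]dec-8-en-7-one, C4 ketal | O1CCOC13CC[C@]2(C)CC=C(C)C(=O)C[C@@H]23 | intermediate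
13 | (1R,5S)-1,8-dimethyl-cis-bicyclo[5.3.0]dec-8-en-7-ol, C4 ketal (C7 not defined) | O1CCOC13CC[C@]2(C)CC=C(C)C(O)C[C@@H]23 | intermediate
14 | (1R,5S)-7-hydroxy-1,8-dimethyl-cis-bicyclo[5.3.0]dec-8-en-4-one (C7 not defined) | O=C1CC[C@]2(C)CC=C(C)C(O)C[C@H]12 | intermediate (not isolated)
15 | (1R,5R)-7-hydroxy-1,8-dimethyl-trans-bicyclo[5.3.0]dec-8-en-4-one (C7 not defined) | O=C1CC[C@]2(C)CC=C(C)C(O)C[C@@H]12 | intermediate
16 | isopropylmagnesium chloride | CC(C)[Mg]Cl | starting material
17 | (1R,4R,5R)-4-isopropyl-1,8-dimethyl-trans-bicyclo[5.3.0]dec-8-ene-4,7-diol (C7 not defined) | CC(C)[C@]1(O)CC[C@]2(C)CC=C(C)C(O)C[C@H]21 | intermediate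
18 | (1R,4R,5R)-4-hydroxy-4-isopropyl-1,8-dimethyl-trans-bicyclo[5.3.0]dec-8-en-7-one | CC(C)[C@]1(O)CC[C@]2(C)CC=C(C)C(=O)C[C@H]21 | intermediate
19 | (1R,4R,5S,6R)-4,6-dihydroxy-4-isopropyl-1,8-dimethyl-trans-bicyclo[5.3.0]dec-8-en-7-one | CC(C)[C@]1(O)CC[C@]2(C)CC=C(C)C(=O)[C@H](O)[C@H]21 | intermediate
20 | 4-(benzyloxy)benzoyl chloride | O=C(Cl)c1ccc(OCc2ccccc2)cc1 | starting material
21 | 6-O-[4-(benzyloxy)benzoyl] ester of 19 | CC(C)[C@]1(O)CC[C@]2(C)CC=C(C)C(=O)[C@H](OC(=O)c3ccc(OCc4ccccc4)cc3)[C@H]21 | intermediate
22 | (1R,4R,5S,6R,8S,9S)-4,8,9-trihydroxy-4-isopropyl-1,8-dimethyl-7-oxo-trans-bicyclo[5.3.0]decan-6-yl 4-(benzyloxy)benzoate | CC(C)[C@]1(O)CC[C@]2(C)C[C@H](O)[C@](C)(O)C(=O)[C@H](OC(=O)c3ccc(OCc4ccccc4)cc3)[C@H]21 | intermediate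
23 | (1R,4R,5S,6R,8S,9S)-4,8,9-trihydroxy-4-isopropyl-1,8-dimethyl-7-oxo-trans-bicyclo[5.3.0]decan-6-yl 4-hydroxybenzoate | CC(C)[C@]1(O)CC[C@]2(C)C[C@H](O)[C@](C)(O)C(=O)[C@H](OC(=O)c3ccc(O)cc3)[C@H]21 | target

## Step count and least certain steps

Total: 16 steps. Longest linear sequence: 16 steps (1 and 2 to 23); 9, 16 and 20 enter as purchased reagents.

Step 4 (key step). The most likely failure is insufficient discrimination between the two enone arms, or aldol self-condensation of the enolisable aliphatic aldehyde outrunning the conjugate addition. The all-carbon tether lacks the heteroatom of the best-precedented substrates and the aldehyde has acidic α-hydrogens. Fallback: starting from 5, the cyclisation is run with an achiral thiazolium carbene (3-benzyl-5-(2-hydroxyethyl)-4-methylthiazolium chloride, Et3N). This should give 6 together with its mirror image, the (1S,5R)-enedione F1, and the racemate is resolved by preparative chromatography on a chiral stationary phase. The route is rejoined at 6.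

Step 10. The most likely failure is that equilibration at C5 does not move far enough to the trans side. The intrinsic preference in a five–seven system with an angular methyl may be small. In addition, a transannular hemiketal between the C7 hydroxyl and the C4 carbonyl can close only in the cis series and would hold material there. Allylic transposition of the C7 alcohol under the acid is a second risk. Fallback: starting from 12, the ketal is hydrolysed while C7 is still the enone. The resulting cis diketone F2 has no hydroxyl and is equilibrated with base to the trans diketone F3, which is separated; F2 is recycled. F3 is re-ketalised selectively at the saturated C4 ketone (as in step 5) to the trans ketal enone F4. Luche reduction then gives the trans ketal alcohol F5, and acid hydrolysis without base treatment gives 15, where the route is rejoined.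

Step 8. The most likely failure is opening of the exocyclic C7–C8 bond of the ethylidene cyclopropane instead of the internal C7–C9 bond. With the extra methyl both modes give secondary radicals, so the bias towards ring enlargement is weaker than in the unsubstituted case. Loss of the dioxolane to the Lewis acid is a second risk. Fallback: starting from 8, methylene cyclopropanation (CH2I2, Et2Zn) gives the unsubstituted siloxycyclopropane F6. FeCl3 in DMF opens it to the β-chloro ketone F7, and NaOAc gives the cycloheptenone F8. α-Iodination (I2, pyridine) gives the 8-iodo enone F9, and methyl cross-coupling (trimethylboroxine, Pd(PPh3)4, K2CO3) gives 12, where the route is rejoined.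

Step 15. The most likely failure is poor facial selectivity or very slow osmylation of the electron-poor trisubstituted alkene, with acyl migration from O6 as a side process on long exposure. Fallback: starting from 19, the dihydroxylation is done before acylation and directed by hydrogen bonding from the upper-face C6 hydroxyl (OsO4 with TMEDA, CH2Cl2, −78 °C), to give the tetraol F10. The cis C8/C9 diol is protected as the acetonide F11 (2,2-dimethoxypropane, pyridinium p-toluenesulfonate). Acylation with 20 gives the ester acetonide F12, and aqueous acetic acid removes the acetonide to give 22, where the route is rejoined.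

Step 13. The most likely failure is delivery of oxygen to the lower face of the enolate, or competing γ-deprotonation at C10 or conjugate addition of the C4 alkoxide to C9. Fallback: starting from 18, if the lower-face alcohol, the (6S)-epimer F13, is what forms, it is esterified under Mitsunobu conditions (PPh3, diisopropyl azodicarboxylate, 4-(benzyloxy)benzoic acid). This inverts C6 and gives 21 directly, where the route is rejoined.

Step 3. The most likely failure is competing Markovnikov oxidation to the methyl ketone. Fallback: starting from 4, iridium-catalysed hydroboration with pinacolborane ([Ir(cod)Cl]2, 1,2-bis(diphenylphosphino)ethane), which leaves ketones alone, gives the terminal pinacol boronate F14. Sodium perborate oxidation gives the primary alcohol F15, and Dess–Martin oxidation gives 5, where the route is rejoined.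

## Further compounds

F1 | step 4 | (1S,5R)-cis-fused bicyclic enedione (enantiomer of 6) | O=C1CC[C@@]2(C)C=CC(=O)C[C@@H]12
F2 | step 10 | (1R,5S)-1,8-dimethyl-cis-bicyclo[5.3.0]dec-8-ene-4,7-dione | O=C1CC[C@]2(C)CC=C(C)C(=O)C[C@H]12
F3 | step 10 | (1R,5R)-1,8-dimethyl-trans-bicyclo[5.3.0]dec-8-ene-4,7-dione | O=C1CC[C@]2(C)CC=C(C)C(=O)C[C@@H]12
F4 | step 10 | (1R,5R)-1,8-dimethyl-trans-bicyclo[5.3.0]dec-8-en-7-one, C4 ethylene ketal | O1CCOC13CC[C@]2(C)CC=C(C)C(=O)C[C@H]23
F5 | step 10 | (1R,5R)-1,8-dimethyl-trans-bicyclo[5.3.0]dec-8-en-7-ol, C4 ethylene ketal (C7 not defined) | O1CCOC13CC[C@]2(C)CC=C(C)C(O)C[C@H]23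
F6 | step 8 | (1R,5S)-siloxycyclopropane with CH2 bridging C7 and C9, C4 ketal | O1CCOC13CC[C@]2(C)CC4CC4(O[Si](CC)(CC)CC)C[C@@H]23
F7 | step 8 | (1R,5S)-9-chloro-1-methyl-cis-bicyclo[5.3.0]decan-7-one, C4 ketal | O1CCOC13CC[C@]2(C)CC(Cl)CC(=O)C[C@@H]23
F8 | step 8 | (1R,5S)-1-methyl-cis-bicyclo[5.3.0]dec-8-en-7-one, C4 ketal | O1CCOC13CC[C@]2(C)CC=CC(=O)C[C@@H]23
F9 | step 8 | (1R,5S)-8-iodo-1-methyl-cis-bicyclo[5.3.0]dec-8-en-7-one, C4 ketal | O1CCOC13CC[C@]2(C)CC=C(I)C(=O)C[C@@H]23
F10 | step 15 | (1R,4R,5S,6R,8S,9S)-4,6,8,9-tetrahydroxy-4-isopropyl-1,8-dimethyl-trans-bicyclo[5.3.0]decan-7-one | CC(C)[C@]1(O)CC[C@]2(C)C[C@H](O)[C@](C)(O)C(=O)[C@H](O)[C@H]21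
F11 | step 15 | 8,9-O-isopropylidene acetal of F10 | CC(C)[C@]1(O)CC[C@]2(C)C[C@@H]3OC(C)(C)O[C@]3(C)C(=O)[C@H](O)[C@H]21
F12 | step 15 | 6-O-[4-(benzyloxy)benzoyl] ester of F11 | CC(C)[C@]1(O)CC[C@]2(C)C[C@@H]3OC(C)(C)O[C@]3(C)C(=O)[C@H](OC(=O)c4ccc(OCc5ccccc5)cc4)[C@H]21
F13 | step 13 | (1R,4R,5S,6S)-4,6-dihydroxy-4-isopropyl-1,8-dimethyl-trans-bicyclo[5.3.0]dec-8-en-7-one (C6 epimer of 19) | CC(C)[C@]1(O)CC[C@]2(C)CC=C(C)C(=O)[C@@H](O)[C@H]21
F14 | step 3 | 4-methyl-4-[3-(4,4,5,5-tetramethyl-1,3,2-dioxaborolan-2-yl)propyl]cyclohexa-2,5-dien-1-one | CC1(C)OB(CCCC2(C)C=CC(=O)C=C2)OC1(C)C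
F15 | step 3 | 4-(3-hydroxypropyl)-4-methylcyclohexa-2,5-dien-1-one | OCCCC1(C)C=CC(=O)C=C1
A1 | alternative 1 | (E)-ene–vinylcyclopropane: 2-methylhepta-1,6-diene with tert-butyldimethylsilyloxy on the allylic carbon and a 1-(triethylsilyloxy)cyclopropyl group on the far alkene terminus | C=C(C)CC[C@H](O[Si](C)(C)C(C)(C)C)/C=C/C1(O[Si](CC)(CC)CC)CC1
A2 | alternative 1 | cis-fused bicyclo[5.3.0]decene with quaternary C1 methyl, C4 tert-butyldimethylsilyl ether and C6=C7 triethylsilyl enol ether | CC(C)(C)[Si](C)(C)O[C@H]1CC[C@]2(C)CCCC(O[Si](CC)(CC)CC)=C[C@@H]21
A3 | alternative 2 | 6-ethenyl-7-methyl-1,4-dioxaspiro[4.4]non-6-ene | C=CC1=C(C)CCC12OCCO2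
A4 | alternative 2 | methyl 2-diazobut-3-enoate | C=CC(=[N+]=[N-])C(=O)OC
A5 | alternative 2 | bicyclic diene ester with C4 ketal, quaternary C1 methyl, C5=C6 and C8=C9, methyl ester on C8 | COC(=O)C1=CC[C@@]2(C)CCC3(OCCO3)C2=CC1
A6 | alternative 3 | 3-(2,2-dimethoxyethyl)cyclopent-2-en-1-one | O=C1C=C(CC(OC)OC)CC1
A7 | alternative 3 | methylmagnesium bromide | C[Mg]Br
A8 | alternative 3 | 2-ethyl-1,3-dithiane-2-carbaldehyde | O=CC1(CC)SCCCS1
A9 | alternative 3 | aldol adduct: cyclopentanone with C1 methyl and 2,2-dimethoxyethyl arm, C6 carbinol bearing the 2-ethyl-1,3-dithian-2-yl group | O=C1CC[C@](C)(CC(OC)OC)[C@H]1[C@@H](O)C2(CC)SCCCS2
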